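G cannot hold the whole charge of L in this flask. In the eta run Z reads 0.211 of G at 3.00 min, and 0.210 at 0.833 min, so at that ratio G takes 82.6% of whatever L has reacted.

- eta: L 10 mM (fed, over 80 s); E 50 µM; the very flask that is asked about, followed so far; the fed solution adds 0.25 times the starting volume
- flask: L 10 mM (fed, over 80 s); E 50 µM; time 10 min; the fed solution adds 0.25 times the starting volume

- eta (time / min: G / %, Z / %, L / %): 0.250: 0.8, 0, 14.1; 0.833: 20.5, 4.3, 38.1; 1.33: 39.7, 7.9, 53.7; 2.00: 58.4, 11.0, 30.7; 3.00: 67.3, 14.2, 20.2

(each reading ± 1 percentage point)

- where most of what was charged as L, at 10 min is found (Z / L / G)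
- the largest share itself, whichever of these holds it, in percent of the L charged

- charges are per starting volume, the dose included; the dosed solution carries all of it
- the earlier runs were read with a standard deviation of 1 percentage point
- percentages count the whole charge, also what has not yet gone in

The open question is how much L stays. After the feed, L falls pseudo-first-order with a specific rate a, but a is falling too: in the eta run we read 0.835 min⁻¹ from 1.33 min to 2.00 min, then 0.419 min⁻¹ up to 3.00 min. That suggests a halves in 0.839 min. But both rates share one reading, with a scatter of 1 percentage point, and their midpoints lie close together.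

A longer baseline helps. Between 0.833 min and 1.33 min the feed brought 37.3% of the charge while L rose 16 points, so in the eta run a reads 0.950 min⁻¹. Against 0.419 min⁻¹, this gives the activity half-life τ, the time in which a halves: 1.20 min.

We must still assume that the halving continues. The 5.83 half-lives left after 3.00 min then hold 0.533 e-foldings of L, so our reckoning leaves L at 11.9% and G at 72.8%.

The forecast says G at 74%, judging that “the active centres seem to die”; our G is lower.

The flask gives G at 77.5%, with Z 15.9% and L 6.64%.

    E → 2 D (k = 0.0139 s⁻¹)
    L + D → X + G (k = 2.36 × 10⁶ M⁻¹ s⁻¹)
    L + X → G + X, rate k3*[X]*[L] (k = 2.17 × 10⁵ M⁻¹ s⁻¹)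
    2 X → Q (k = 4.00 × 10⁷ M⁻¹ s⁻¹)
    G ⇌ Z (K = 0.205, k = 0.0388 s⁻¹)

In this flask L ends below our 11.9%, and the forecast's share stands within its margin. E has a half-life of 0.83 min by its conversion into D, short against 10 min, and 0.024% of its charge remains at that time. L still stands at 6.6% then and at 6.19% after 100 min, with G at 77.9%: a dead-end polymerisation.

For the neighbour flask stopped at 2.5 min, τ carries L from the 30.7% read at 2.00 min to 24.1%. That flask holds 23.3%.

The runs were computed for an exercise, noise included.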